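**Plan**

- Retrosynthetic cuts, in order: the O–benzyl bonds at O5 and O2′ and the C7–O bond (back to C7–Br); the O1–C8a bond of ring C; the C3–C4 bond (aldol, then oxidation to the 1,3-diketone); the C4–C4a bond (ortho-formylation); the C5–O bond (C–H borylation/oxidation of 2,6-dibromoanisole).
- Forward: rings A and B are bought as benzene rings. Ring A is hydroxylated, formylated and benzylated, joined to the ring B acetophenone through C3–C4, and oxidised to the diketone. Ring C closes last by copper-catalysed O-arylation, then C7–Br becomes C7–OH and the benzyl groups are removed.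
- Enabling feature: in ring A the methoxy carbon C8 lies between C8a (which carries O1) and C7 (which carries OH). A 2,6-dibromoanisole unit therefore holds both oxygens as bromides, and O1 is supplied by the enolate oxygen on C2 of the chain, never by a ring A phenol.
- Stereochemistry: the target has no stereocentre; the carbinol carbon of aldol 8 is racemic and is erased by the oxidation in step 6.

Key step: step 7

Remark: diketone 9 is drawn in the diketo form although it should exist largely as the chelated enol; compounds 1 and 6 are taken as purchased.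

**Route**

Step 1
Reactants: 1 2,6-dibromoanisole (1,3-dibromo-2-methoxybenzene)
Product: 3 3,5-dibromo-4-methoxyphenol, via pinacol boronate 2 (not isolated)
Conditions: [Ir(OMe)(cod)]2 (1.5 mol %), 4,4′-di-tert-butyl-2,2′-bipyridine (3 mol %), B2pin2 (0.6 equiv), THF, 80 °C, sealed tube; then NaBO3·4H2O, THF/H2O, rt
Reagents that add atoms: sodium perborate (NaBO3·4H2O), [Na+].[O-]OB=O (phenol oxygen of 3); bis(pinacolato)diboron, CC1(C)OB(OC1(C)C)B1OC(C)(C)C(C)(C)O1 (boryl group of intermediate 2 only)
Why: Iridium-catalysed aromatic C–H borylation is sterically controlled and should take the only C–H of 1 without an ortho substituent (para to the methoxy group) while leaving both C–Br bonds alone, and the crude boronate is oxidised to the phenol in the same flask (one-pot C–H borylation/oxidation).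

Step 2
Reactants: 3 3,5-dibromo-4-methoxyphenol
Product: 4 2,4-dibromo-6-hydroxy-3-methoxybenzaldehyde
Conditions: MgCl2 (2 equiv), Et3N (4 equiv), (CH2O)n (6 equiv), MeCN, reflux; aq HCl work-up
Reagents that add atoms: formaldehyde (as paraformaldehyde), C=O
Why: Magnesium-mediated ortho-formylation of a phenol (Casnati–Skattebøl reaction): the magnesium phenoxide delivers formaldehyde only ortho to oxygen, the two ortho positions of 3 are equivalent, and the salicyl alkoxide is oxidised to the aldehyde by hydride transfer to a second formaldehyde.

Step 3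
Reactants: 4 2,4-dibromo-6-hydroxy-3-methoxybenzaldehyde
Product: 5 6-(benzyloxy)-2,4-dibromo-3-methoxybenzaldehyde
Conditions: BnBr (1.2 equiv), K2CO3 (2 equiv), DMF, 50 °C
Reagents that add atoms: benzyl bromide, BrCc1ccccc1
Why: Williamson ether synthesis on the acidic, carbonyl-conjugated phenoxide installs the benzyl ether that protects the future 5-OH.

Step 4
Reactants: 6 1-(2-hydroxy-4,5-dimethoxyphenyl)ethanone
Product: 7 1-[2-(benzyloxy)-4,5-dimethoxyphenyl]ethanone
Conditions: BnBr (1.2 equiv), K2CO3 (2 equiv), DMF, 70 °C
Reagents that add atoms: benzyl bromide, BrCc1ccccc1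
Why: Williamson ether synthesis; warming in DMF overcomes the hydrogen bond of the phenol to the ketone and gives the benzyl ether that protects the future 2′-OH.

Step 5
Reactants: 7 1-[2-(benzyloxy)-4,5-dimethoxyphenyl]ethanone; 5 6-(benzyloxy)-2,4-dibromo-3-methoxybenzaldehyde
Product: 8 rac-3-[6-(benzyloxy)-2,4-dibromo-3-methoxyphenyl]-1-[2-(benzyloxy)-4,5-dimethoxyphenyl]-3-hydroxypropan-1-one
Conditions: 7, LiN(iPr)2 (1.1 equiv), THF, −78 °C; then 5, −78 °C; AcOH quench at −78 °C
Reagents that add atoms: none
Why: Directed aldol addition of the preformed lithium enolate of methyl ketone 7 to the non-enolisable aldehyde 5, with cold protonation to prevent retro-aldol and dehydration; the new carbinol stereocentre is uncontrolled (racemate) and is removed in step 6.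

Step 6
Reactants: 8 rac-3-[6-(benzyloxy)-2,4-dibromo-3-methoxyphenyl]-1-[2-(benzyloxy)-4,5-dimethoxyphenyl]-3-hydroxypropan-1-one
Product: 9 1-[6-(benzyloxy)-2,4-dibromo-3-methoxyphenyl]-3-[2-(benzyloxy)-4,5-dimethoxyphenyl]propane-1,3-dione
Conditions: IBX (2-iodoxybenzoic acid, 3 equiv), EtOAc, 77 °C
Reagents that add atoms: none
Why: Oxidation of a β-hydroxy ketone to a β-diketone with the pentavalent iodine reagent IBX in hot ethyl acetate, a method that should stop at the 1,3-diketone and tolerate benzyl ethers and aryl bromides.

Step 7
Reactants: 9 1-[6-(benzyloxy)-2,4-dibromo-3-methoxyphenyl]-3-[2-(benzyloxy)-4,5-dimethoxyphenyl]propane-1,3-dione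
Product: 10 5-(benzyloxy)-2-[2-(benzyloxy)-4,5-dimethoxyphenyl]-7-bromo-8-methoxy-4H-chromen-4-one
Conditions: CuI (10 mol %), 1,10-phenanthroline (20 mol %), K3PO4 (2 equiv), DMF (0.05 M), 90 °C, Ar
Reagents that add atoms: none
Why: K3PO4 should convert 9 into its chelating potassium diketonate, which binds monovalent copper (CuI/1,10-phenanthroline) at oxygen and places the metal next to the C–Br bond ortho to the aroyl carbonyl; insertion into that bond gives a trivalent-copper aryl enolate, and C–O reductive elimination forms O1–C8a and returns monovalent copper. The closest known reaction type is the copper-catalysed intramolecular Ullmann O-arylation of 1-(2-haloaryl)-1,3-diketones to flavones, and an uncatalysed addition–elimination at the same carbonyl-activated bromide would converge on the same product. Ring C closes as a six-membered ring through the enolate oxygen on C2 (O-arylation via a seven-membered copper chelate), since closure through the central carbon would give a four-membered ring and the oxygen on C4 cannot reach a bromide. No stereocentre is formed. The step needs chemoselectivity between the two C–Br bonds: only the one flanked by the acyl group lies within reach of the tethered enolate oxygen, so the distal bromide (the future C7) should survive, and dilution keeps intermolecular arylation slow. Because O1 comes from the chain, the methoxy group flanked by the two bromines can only end up at C8, the benzylated oxygen of ring B cannot compete, and no acid is present that could open and re-close the pyranone.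

Step 8
Reactants: 10 5-(benzyloxy)-2-[2-(benzyloxy)-4,5-dimethoxyphenyl]-7-bromo-8-methoxy-4H-chromen-4-one
Product: 12 5-(benzyloxy)-2-[2-(benzyloxy)-4,5-dimethoxyphenyl]-7-hydroxy-8-methoxy-4H-chromen-4-one, via C7 pinacol boronate 11 (not isolated)
Conditions: Pd(dppf)Cl2 (5 mol %), B2pin2 (1.5 equiv), KOAc (3 equiv), 1,4-dioxane, 90 °C; filter, concentrate; then NaBO3·4H2O, THF/H2O, rt
Reagents that add atoms: sodium perborate (NaBO3·4H2O), [Na+].[O-]OB=O (C7 oxygen of 12); bis(pinacolato)diboron, CC1(C)OB(OC1(C)C)B1OC(C)(C)C(C)(C)O1 (boryl group of intermediate 11 only)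
Why: Miyaura borylation (zerovalent palladium inserts into the remaining C7–Br bond, acetate-assisted transmetalation from B2pin2) followed by perborate oxidation of the C–B bond through 1,2-aryl migration from boron to oxygen, which is mild enough for the 4-pyranone and the benzyl ethers.

Step 9
Reactants: 12 5-(benzyloxy)-2-[2-(benzyloxy)-4,5-dimethoxyphenyl]-7-hydroxy-8-methoxy-4H-chromen-4-one
Product: 13 5,7-dihydroxy-2-(2-hydroxy-4,5-dimethoxyphenyl)-8-methoxy-4H-chromen-4-one (CNP0497620.0)
Conditions: H2 (1 atm), 10% Pd/C, EtOAc/MeOH, rt
Reagents that add atoms: none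
Why: Catalytic hydrogenolysis of the two benzyl aryl ethers over palladium on carbon at room temperature, conditions under which the methyl ethers and the flavone C2–C3 double bond are normally retained.

**Compound list**

1 | 2,6-dibromoanisole (1,3-dibromo-2-methoxybenzene) | COc1c(Br)cccc1Br | starting material
2 | 2-(3,5-dibromo-4-methoxyphenyl)-4,4,5,5-tetramethyl-1,3,2-dioxaborolane | COc1c(Br)cc(B2OC(C)(C)C(C)(C)O2)cc1Br | intermediate (not isolated)
3 | 3,5-dibromo-4-methoxyphenol | COc1c(Br)cc(O)cc1Br | intermediate
4 | 2,4-dibromo-6-hydroxy-3-methoxybenzaldehyde | COc1c(Br)cc(O)c(C=O)c1Br | intermediate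
5 | 6-(benzyloxy)-2,4-dibromo-3-methoxybenzaldehyde | COc1c(Br)cc(OCc2ccccc2)c(C=O)c1Br | intermediate
6 | 1-(2-hydroxy-4,5-dimethoxyphenyl)ethanone | COc1cc(O)c(C(C)=O)cc1OC | starting material
7 | 1-[2-(benzyloxy)-4,5-dimethoxyphenyl]ethanone | COc1cc(OCc2ccccc2)c(C(C)=O)cc1OC | intermediate
8 | rac-3-[6-(benzyloxy)-2,4-dibromo-3-methoxyphenyl]-1-[2-(benzyloxy)-4,5-dimethoxyphenyl]-3-hydroxypropan-1-one (racemic at the carbinol carbon) | COc1c(Br)cc(OCc2ccccc2)c(C(O)CC(=O)c2cc(OC)c(OC)cc2OCc2ccccc2)c1Br | intermediate
9 | 1-[6-(benzyloxy)-2,4-dibromo-3-methoxyphenyl]-3-[2-(benzyloxy)-4,5-dimethoxyphenyl]propane-1,3-dione | COc1c(Br)cc(OCc2ccccc2)c(C(=O)CC(=O)c2cc(OC)c(OC)cc2OCc2ccccc2)c1Br | intermediate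
10 | 5-(benzyloxy)-2-[2-(benzyloxy)-4,5-dimethoxyphenyl]-7-bromo-8-methoxy-4H-chromen-4-one | COc1cc(OCc2ccccc2)c(-c2cc(=O)c3c(OCc4ccccc4)cc(Br)c(OC)c3o2)cc1OC | intermediate
11 | 5-(benzyloxy)-2-[2-(benzyloxy)-4,5-dimethoxyphenyl]-8-methoxy-7-(4,4,5,5-tetramethyl-1,3,2-dioxaborolan-2-yl)-4H-chromen-4-one | COc1cc(OCc2ccccc2)c(-c2cc(=O)c3c(OCc4ccccc4)cc(B4OC(C)(C)C(C)(C)O4)c(OC)c3o2)cc1OC | intermediate (not isolated)
12 | 5-(benzyloxy)-2-[2-(benzyloxy)-4,5-dimethoxyphenyl]-7-hydroxy-8-methoxy-4H-chromen-4-one | COc1cc(OCc2ccccc2)c(-c2cc(=O)c3c(OCc4ccccc4)cc(O)c(OC)c3o2)cc1OC | intermediate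
13 | 5,7-dihydroxy-2-(2-hydroxy-4,5-dimethoxyphenyl)-8-methoxy-4H-chromen-4-one | COc1cc(O)c(-c2cc(=O)c3c(O)cc(O)c(OC)c3o2)cc1OC | target

**Step count and risks**

Total: 9 steps. Longest linear sequence: 8 steps (steps 1, 2, 3, 5, 6, 7, 8, 9).

Steps most likely to fail:

1. Step 2. The attack of magnesium-bound formaldehyde on a ring carbon deactivated by two bromines and flanked by one of them may stall, and prolonged heating may lead to methoxymethylation instead of formylation. The fallback replaces electrophilic substitution by directed ortho-metalation. It sets out from phenol 3, which would be converted (MOMCl, iPr2NEt, CH2Cl2) into 1,3-dibromo-2-methoxy-5-(methoxymethoxy)benzene F1. Deprotonation with LiN(iPr)2 in THF at −78 °C should occur at the C–H flanked by the acetal oxygen and a bromine; an amide base does not exchange the bromines, and the low temperature keeps the ortho-bromo aryllithium from losing LiBr. Trapping with DMF would give 2,4-dibromo-3-methoxy-6-(methoxymethoxy)benzaldehyde F2. HCl in MeOH would then remove the acetal, and the sequence comes back to the route at aldehyde 4.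

2. Step 7. The copper catalyst may also insert into the distal C–Br bond (para to the carbonyl), which would lead to intermolecular arylation or reductive loss of that bromine, or the hindered diketonate may undergo retro-Claisen cleavage before it cyclises. The fallback changes the reaction class from metal-catalysed coupling to uncatalysed nucleophilic aromatic substitution. Setting out from 9, the caesium enolate (Cs2CO3, dry DMSO, 100–110 °C, high dilution) would close ring C by addition–elimination at the bromide ortho to the carbonyl, the only one that is both activated and within reach of the tethered oxygen; with no metal present, nothing inserts into the distal bromide. The fallback comes back to the route at 10 and makes no new compound (F0).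

3. Step 8. Reductive loss of bromine during the palladium-catalysed borylation, protodeboronation of the aryl boronate, or attack of the basic peroxide on the pyranone may erode the C7 oxygenation. The fallback is a direct palladium-catalysed C–O coupling instead of borylation/oxidation. It sets out from 10, which with benzyl alcohol (Pd2(dba)3, tBuBrettPhos, Cs2CO3, toluene, 90 °C) would give 5,7-bis(benzyloxy)-2-[2-(benzyloxy)-4,5-dimethoxyphenyl]-8-methoxy-4H-chromen-4-one F3. Hydrogenolysis under the conditions of step 9 would then remove all three benzyl groups at once, and the sequence comes back to the route at target 13.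

**Further compounds**

F1 | step 2 | 1,3-dibromo-2-methoxy-5-(methoxymethoxy)benzene | COCOc1cc(Br)c(OC)c(Br)c1
F2 | step 2 | 2,4-dibromo-3-methoxy-6-(methoxymethoxy)benzaldehyde | COCOc1cc(Br)c(OC)c(Br)c1C=O
F0 | step 7 | none | none
F3 | step 8 | 5,7-bis(benzyloxy)-2-[2-(benzyloxy)-4,5-dimethoxyphenyl]-8-methoxy-4H-chromen-4-one | COc1cc(OCc2ccccc2)c(-c2cc(=O)c3c(OCc4ccccc4)cc(OCc4ccccc4)c(OC)c3o2)cc1OC
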